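**Retrosynthetic overview**
1. Target 35 comes from the 1,4-dimethoxynaphthalene 34 by oxidative demethylation, and 34 from sulfone 33 by Pd/hydride removal of a phenylsulfonyl group at C13' (side chain numbered C1' at the naphthalene to C25' at the cyclohexene).
2. 33 is cut at C10'–C11': a nickel-catalysed stereoconvergent alkyl–alkyl Suzuki coupling joins the B-alkyl-9-BBN of alkene 11 (C1'–C10', carries C7') to the secondary bromide 31 (C11'–C25' plus ring), used as all four C11'/C13' stereoisomers.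
3. Enabling feature: the C14'=C15' trisubstituted alkene makes C13' allylic, so PhSO2 can sit on C13', gamma to C11'. There it lets C12'–C13' be made from sulfone 27 and racemic propylene oxide, offers a sulfonyl oxygen for a six-membered chelate to nickel bound at C11', and later leaves through a π-allyl that returns the E alkene.
4. 11 comes from (S)-citronellal (C7') by methylenation, ozonolysis, acetylide extension, then carboalumination and nickel coupling with benzylic chloride 2. 27 comes from a B-alkyl Suzuki coupling of alkenyl iodide 20 (ring stereocentre by CBS reduction then Johnson–Claisen shift) with triene sulfone 25 (from geranyl bromide).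
5. Rings: none is built; the cyclohexene ring (from 12) and the naphthalene (from 1) are bought, and the quinone ring is unveiled last (step 23).

Key step: step 21

Remark: primed locants (C1'–C25') refer to the side chain of the target throughout.
Assumption: the (S,S)-diamine–nickel catalyst is taken to give the 11'S centre; if a model coupling shows the opposite sense, the (R,R)-ligand is used and nothing else changes.
Assumption: 1 and 12 are treated as catalogue compounds.

Step 1
Reactants: 1 1,4-dimethoxy-2-methylnaphthalene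
Product: 2 2-(chloromethyl)-1,4-dimethoxy-3-methylnaphthalene
Conditions: (CH2O)n, conc. aq HCl, AcOH, 60 °C
Reagents that add atoms: formaldehyde (as paraformaldehyde), C=O; hydrogen chloride, Cl
Why: Blanc chloromethylation should attack C3, the only free position of the dimethoxy-substituted ring and ortho to a methoxy group.

Step 2
Reactants: 3 (S)-citronellal
Product: 4 (4S)-4,8-dimethylnona-1,7-diene
Conditions: Ph3PCH3Br, KN(SiMe3)2, THF, −78 °C → rt
Reagents that add atoms: methyltriphenylphosphonium bromide, C[P+](c1ccccc1)(c1ccccc1)c1ccccc1.[Br-]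
Why: Wittig methylenation of the aldehyde; the stereocentre is beta to the carbonyl and cannot epimerise.

Step 3
Reactants: 4 (4S)-4,8-dimethylnona-1,7-diene
Product: 6 (4S)-4-methylhept-6-enal, via secondary ozonide 5 (not isolated)
Conditions: O3 (1 equiv, Sudan Red 7B end point), CH2Cl2, −78 °C; then Me2S, −78 °C → rt
Reagents that add atoms: ozone, [O-][O+]=O
Why: Chemoselective ozonolysis with reductive work-up; the electron-rich trisubstituted alkene should react much faster than the monosubstituted one.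

Step 4
Reactants: 6 (4S)-4-methylhept-6-enal
Product: 7 (4S)-4-methylhept-6-en-1-ol
Conditions: NaBH4, MeOH, 0 °C
Reagents that add atoms: none
Why: Borohydride reduction of an aldehyde to the primary alcohol.

Step 5
Reactants: 7 (4S)-4-methylhept-6-en-1-ol
Product: 8 (4S)-7-iodo-4-methylhept-1-ene
Conditions: I2, PPh3, imidazole, CH2Cl2, 0 °C → rt
Reagents that add atoms: iodine, I-I
Why: Garegg–Samuelsson (Appel-type) iodination of a primary alcohol.

Step 6
Reactants: 8 (4S)-7-iodo-4-methylhept-1-ene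
Product: 9 (4S)-4-methylnon-1-en-8-yne
Conditions: LiC≡CH·H2NCH2CH2NH2, DMSO, rt
Reagents that add atoms: lithium acetylide (ethylenediamine complex), [Li]C#C
Why: SN2 alkylation of acetylide by an unhindered primary iodide.

Step 7
Reactants: 9 (4S)-4-methylnon-1-en-8-yne; 2 2-(chloromethyl)-1,4-dimethoxy-3-methylnaphthalene
Product: 11 2-[(2E,7S)-3,7-dimethyldeca-2,9-dien-1-yl]-1,4-dimethoxy-3-methylnaphthalene, via alkenylalane 10 (not isolated)
Conditions: Me3Al, Cp2ZrCl2 (0.25 equiv), ClCH2CH2Cl, 0 °C → rt; volatiles removed; then 2, NiCl2(PPh3)2 (3 mol%) reduced by n-BuLi to zerovalent nickel, THF, 0 °C → rt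
Reagents that add atoms: trimethylaluminium, C[Al](C)C
Why: Negishi zirconium-catalysed syn-carboalumination of the terminal alkyne (much faster than that of the monosubstituted alkene) fixes the E geometry of C2'=C3', and the alkenylalane then undergoes nickel-catalysed cross-coupling with the benzylic chloride with retention.

Step 8
Reactants: 12 2,4,4-trimethylcyclohex-2-en-1-one
Product: 13 (1R)-2,4,4-trimethylcyclohex-2-en-1-ol
Conditions: (S)-2-methyl-CBS-oxazaborolidine (10 mol%), BH3·SMe2, THF, −20 °C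
Reagents that add atoms: none
Why: Corey–Bakshi–Shibata reduction; with the 2-methylalkenyl arm as the large group the (S)-catalyst should give the (R)-carbinol.

Step 9
Reactants: 13 (1R)-2,4,4-trimethylcyclohex-2-en-1-ol
Product: 15 ethyl 2-[(1S)-2,6,6-trimethylcyclohex-2-en-1-yl]acetate, via ketene acetal 14 (not isolated)
Conditions: MeC(OEt)3, EtCO2H (cat.), xylene, 140 °C, EtOH distilled off
Reagents that add atoms: triethyl orthoacetate, CC(OCC)(OCC)OCC
Why: Johnson–Claisen [3,3] rearrangement; suprafacial transfer from C–O to C–C on the same ring face should turn the (R)-carbinol centre into the (S)-configured ring CH between C(CH3)= and C(CH3)2.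

Step 10
Reactants: 15 ethyl 2-[(1S)-2,6,6-trimethylcyclohex-2-en-1-yl]acetate
Product: 16 2-[(1S)-2,6,6-trimethylcyclohex-2-en-1-yl]ethan-1-ol
Conditions: LiAlH4, Et2O, 0 °C
Reagents that add atoms: none
Why: Hydride reduction of an ester to the primary alcohol.

Step 11
Reactants: 16 2-[(1S)-2,6,6-trimethylcyclohex-2-en-1-yl]ethan-1-ol
Product: 17 (6S)-6-(2-iodoethyl)-1,5,5-trimethylcyclohex-1-ene
Conditions: I2, PPh3, imidazole, CH2Cl2, 0 °C → rt
Reagents that add atoms: iodine, I-I
Why: Garegg–Samuelsson iodination of a primary alcohol.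

Step 12
Reactants: 17 (6S)-6-(2-iodoethyl)-1,5,5-trimethylcyclohex-1-ene
Product: 18 (6S)-6-(but-3-yn-1-yl)-1,5,5-trimethylcyclohex-1-ene
Conditions: LiC≡CH·H2NCH2CH2NH2, DMSO, rt
Reagents that add atoms: lithium acetylide (ethylenediamine complex), [Li]C#C
Why: SN2 alkylation of acetylide by a primary iodide.

Step 13
Reactants: 18 (6S)-6-(but-3-yn-1-yl)-1,5,5-trimethylcyclohex-1-ene
Product: 20 (6S)-6-[(3E)-4-iodo-3-methylbut-3-en-1-yl]-1,5,5-trimethylcyclohex-1-ene, via alkenylalane 19 (not isolated)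
Conditions: Me3Al, Cp2ZrCl2 (0.25 equiv), ClCH2CH2Cl, rt; then I2, THF, −30 °C
Reagents that add atoms: trimethylaluminium, C[Al](C)C; iodine, I-I
Why: Negishi syn-carboalumination followed by iodinolysis with retention should give the E alkene C22'=C23' as one isomer.

Step 14
Reactants: 21 geranyl bromide
Product: 22 geranyl phenyl sulfone
Conditions: PhSO2Na, DMF, rt
Reagents that add atoms: sodium benzenesulfinate, [Na+].[O-]S(=O)c1ccccc1
Why: SN2 S-alkylation of the sulfinate by a primary allylic bromide, with the E alkene untouched.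

Step 15
Reactants: 22 geranyl phenyl sulfone
Product: 23 (2E,6E)-2,6-dimethyl-8-(phenylsulfonyl)octa-2,6-dien-1-ol
Conditions: SeO2 (cat.), t-BuOOH, salicylic acid (cat.), CH2Cl2, rt
Reagents that add atoms: tert-butyl hydroperoxide, CC(C)(C)OO
Why: Riley-type SeO2/t-BuOOH allylic oxidation (ene reaction then [2,3] shift) should hydroxylate the E-methyl of the terminal, more electron-rich alkene.

Step 16
Reactants: 23 (2E,6E)-2,6-dimethyl-8-(phenylsulfonyl)octa-2,6-dien-1-ol
Product: 24 (2E,6E)-2,6-dimethyl-8-(phenylsulfonyl)octa-2,6-dienal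
Conditions: MnO2, CH2Cl2, rt
Reagents that add atoms: none
Why: MnO2 oxidation of an allylic alcohol to the enal without alkene isomerisation.

Step 17
Reactants: 24 (2E,6E)-2,6-dimethyl-8-(phenylsulfonyl)octa-2,6-dienal
Product: 25 [(2E,6E)-3,7-dimethylnona-2,6,8-trien-1-yl] phenyl sulfone
Conditions: Ph3PCH3Br, KN(SiMe3)2, THF; 24 added to the preformed ylide at −78 °C, then 0 °C
Reagents that add atoms: methyltriphenylphosphonium bromide, C[P+](c1ccccc1)(c1ccccc1)c1ccccc1.[Br-]
Why: Wittig methylenation; addition of the ylide to the enal at −78 °C should outrun proton transfer from the allylic sulfone.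

Step 18
Reactants: 25 [(2E,6E)-3,7-dimethylnona-2,6,8-trien-1-yl] phenyl sulfone; 20 (6S)-6-[(3E)-4-iodo-3-methylbut-3-en-1-yl]-1,5,5-trimethylcyclohex-1-ene
Product: 27 (2E,6E,10E)-3,7,11-trimethyl-13-[(1S)-2,6,6-trimethylcyclohex-2-en-1-yl]trideca-2,6,10-trien-1-yl phenyl sulfone, via B-alkyl-9-BBN 26 (not isolated)
Conditions: 9-BBN dimer, THF, 0 °C → rt; then 20, Pd(dppf)Cl2 (5 mol%), AsPh3, Cs2CO3, DMF/THF/H2O, rt
Reagents that add atoms: none
Why: 9-BBN should add anti-Markovnikov to the monosubstituted terminus of the diene only, and B-alkyl Suzuki–Miyaura coupling with the alkenyl iodide proceeds with retention of the E geometry.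

Step 19
Reactants: 27 (2E,6E,10E)-3,7,11-trimethyl-13-[(1S)-2,6,6-trimethylcyclohex-2-en-1-yl]trideca-2,6,10-trien-1-yl phenyl sulfone; 28 (±)-propylene oxide
Product: 30 (5E,9E,13E)-6,10,14-trimethyl-4-(phenylsulfonyl)-16-[(1S)-2,6,6-trimethylcyclohex-2-en-1-yl]hexadeca-5,9,13-trien-2-ol (all four C2/C4 stereoisomers), via lithiated sulfone 29 (not isolated)
Conditions: n-BuLi, THF/DMPU, −78 °C; then 28, −78 °C → rt; H2O
Reagents that add atoms: none
Why: Alpha-alkylation of the allylic sulfone carbanion at the unsubstituted epoxide carbon forms C12'–C13'; the two new centres (C11', C13') are left uncontrolled because neither needs control here.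

Step 20
Reactants: 30 the hydroxy sulfone of step 19
Product: 31 [(5E,9E,13E)-2-bromo-6,10,14-trimethyl-16-[(1S)-2,6,6-trimethylcyclohex-2-en-1-yl]hexadeca-5,9,13-trien-4-yl] phenyl sulfone (all four C2/C4 stereoisomers)
Conditions: CBr4, PPh3, CH2Cl2, 0 °C → rt
Reagents that add atoms: carbon tetrabromide, BrC(Br)(Br)Br
Why: Appel bromination of the secondary alcohol under neutral conditions; its stereochemical course is irrelevant.

Step 21
Reactants: 11 2-[(2E,7S)-3,7-dimethyldeca-2,9-dien-1-yl]-1,4-dimethoxy-3-methylnaphthalene; 31 the gamma-bromo sulfone of step 20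
Product: 33 2-[(2E,7R,11S,14E,18E,22E)-3,7,11,15,19,23-hexamethyl-13-(phenylsulfonyl)-25-[(1S)-2,6,6-trimethylcyclohex-2-en-1-yl]pentacosa-2,14,18,22-tetraen-1-yl]-1,4-dimethoxy-3-methylnaphthalene (both C13' epimers), via B-alkyl-9-BBN 32 (not isolated)
Conditions: 11 (1.5 equiv), 9-BBN dimer, i-Pr2O, rt → 60 °C; 32 premixed with KOt-Bu and n-hexanol; then 31, NiBr2·diglyme (10 mol%), (S,S)-N,N'-dimethyl-1,2-diphenylethane-1,2-diamine (12 mol%), i-Pr2O, rt
Reagents that add atoms: none
Why: Hydroboration of the monosubstituted alkene of 11 gives the primary borane 32, whose alkoxide ate complex transmetallates to a chiral diamine–nickel species; this abstracts bromine from 31, recaptures the secondary C11' radical and reductively eliminates to form C10'–C11'. The closest known reaction type is the nickel/chiral-diamine stereoconvergent alkyl–alkyl Suzuki–Miyaura coupling of racemic unactivated secondary bromides that carry a carbamate, sulfonamide or sulfone oxygen as directing group; no ring is closed. Because C11' passes through a planar radical, both C11' epimers of 31 converge, and the new 11'S centre is set by the (S,S)-diamine–nickel catalyst, not by the substrate. The step needs the catalyst to tell CH3 from the C12' chain at C11': the sulfonyl oxygen on C13', gamma to the bromide, can bind nickel in a six-membered chelate and so marks the C12' arm. It also needs the radical to survive: the nearest alkene (C14'=C15') makes it a 4-pentenyl radical with no fast cyclisation mode, and the C7' centre of 32 is remote and untouched. The uncontrolled C13' centre lies in the chelate and may lower selectivity for one epimer series, but step 22 erases it, so four stereoisomers of 31 should funnel into one C11' configuration.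

Step 22
Reactants: 33 the coupled sulfone of step 21
Product: 34 2-[(2E,7R,11S,14E,18E,22E)-3,7,11,15,19,23-hexamethyl-25-[(1S)-2,6,6-trimethylcyclohex-2-en-1-yl]pentacosa-2,14,18,22-tetraen-1-yl]-1,4-dimethoxy-3-methylnaphthalene
Conditions: PdCl2(dppp) (5 mol%), LiBHEt3, THF, 0 °C
Reagents that add atoms: none
Why: Palladium-catalysed reductive desulfonylation: ionisation to a π-allylpalladium and hydride delivery to the less substituted terminus (C13') should restore the E alkene C14'=C15' and erase the C13' centre.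

Step 23
Reactants: 34 the dimethyl ether of step 22
Product: 35 2-methyl-3-[(2E,7R,11S,14E,18E,22E)-3,7,11,15,19,23-hexamethyl-25-[(1S)-2,6,6-trimethylcyclohex-2-en-1-yl]pentacosa-2,14,18,22-tetraen-1-yl]naphthalene-1,4-dione
Conditions: (NH4)2Ce(NO3)6, MeCN/H2O, 0 °C
Reagents that add atoms: water, O
Why: Oxidative demethylation of the 1,4-dimethoxyarene to the quinone; isolated trisubstituted alkenes should survive brief exposure at 0 °C.

**Compound list**
1 | 1,4-dimethoxy-2-methylnaphthalene | COc1c(C)cc(OC)c2ccccc12 | starting material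
2 | 2-(chloromethyl)-1,4-dimethoxy-3-methylnaphthalene | COc1c(C)c(CCl)c(OC)c2ccccc12 | intermediate
3 | (S)-citronellal, (3S)-3,7-dimethyloct-6-enal | O=CC[C@@H](C)CCC=C(C)C | starting material
4 | (4S)-4,8-dimethylnona-1,7-diene | C=CC[C@@H](C)CCC=C(C)C | intermediate
5 | 3,3-dimethyl-5-[(3S)-3-methylhex-5-en-1-yl]-1,2,4-trioxolane (secondary ozonide) | C=CC[C@@H](C)CCC1OOC(C)(C)O1 | intermediate
6 | (4S)-4-methylhept-6-enal | C=CC[C@@H](C)CCC=O | intermediate
7 | (4S)-4-methylhept-6-en-1-ol | C=CC[C@@H](C)CCCO | intermediate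
8 | (4S)-7-iodo-4-methylhept-1-ene | C=CC[C@@H](C)CCCI | intermediate
9 | (4S)-4-methylnon-1-en-8-yne | C=CC[C@@H](C)CCCC#C | intermediate
10 | dimethyl[(1E,6S)-2,6-dimethylnona-1,8-dien-1-yl]alane | C=CC[C@@H](C)CCC/C(C)=C/[Al](C)C | intermediate
11 | 2-[(2E,7S)-3,7-dimethyldeca-2,9-dien-1-yl]-1,4-dimethoxy-3-methylnaphthalene (fragment 1) | C=CC[C@@H](C)CCC/C(C)=C/Cc1c(C)c(OC)c2ccccc2c1OC | intermediate
12 | 2,4,4-trimethylcyclohex-2-en-1-one | CC1=CC(C)(C)CCC1=O | starting material
13 | (1R)-2,4,4-trimethylcyclohex-2-en-1-ol | O[C@@H]1CCC(C)(C)C=C1C | intermediate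
14 | (6R)-6-[(1-ethoxyethenyl)oxy]-1,3,3-trimethylcyclohex-1-ene (ketene acetal) | C=C(OCC)O[C@@H]1CCC(C)(C)C=C1C | intermediate
15 | ethyl 2-[(1S)-2,6,6-trimethylcyclohex-2-en-1-yl]acetate | CC1=CCCC(C)(C)[C@@H]1CC(=O)OCC | intermediate
16 | 2-[(1S)-2,6,6-trimethylcyclohex-2-en-1-yl]ethan-1-ol | CC1=CCCC(C)(C)[C@@H]1CCO | intermediate
17 | (6S)-6-(2-iodoethyl)-1,5,5-trimethylcyclohex-1-ene | CC1=CCCC(C)(C)[C@@H]1CCI | intermediate
18 | (6S)-6-(but-3-yn-1-yl)-1,5,5-trimethylcyclohex-1-ene | CC1=CCCC(C)(C)[C@@H]1CCC#C | intermediate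
19 | dimethyl{(1E)-2-methyl-4-[(1S)-2,6,6-trimethylcyclohex-2-en-1-yl]but-1-en-1-yl}alane | CC1=CCCC(C)(C)[C@@H]1CC/C(C)=C/[Al](C)C | intermediate
20 | (6S)-6-[(3E)-4-iodo-3-methylbut-3-en-1-yl]-1,5,5-trimethylcyclohex-1-ene | CC1=CCCC(C)(C)[C@@H]1CC/C(C)=C/I | intermediate
21 | geranyl bromide, (2E)-1-bromo-3,7-dimethylocta-2,6-diene | CC(C)=CCC/C(C)=C/CBr | starting material
22 | geranyl phenyl sulfone, [(2E)-3,7-dimethylocta-2,6-dien-1-yl] phenyl sulfone | CC(C)=CCC/C(C)=C/CS(=O)(=O)c1ccccc1 | intermediate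
23 | (2E,6E)-2,6-dimethyl-8-(phenylsulfonyl)octa-2,6-dien-1-ol | OC/C(C)=C/CC/C(C)=C/CS(=O)(=O)c1ccccc1 | intermediate
24 | (2E,6E)-2,6-dimethyl-8-(phenylsulfonyl)octa-2,6-dienal | O=C/C(C)=C/CC/C(C)=C/CS(=O)(=O)c1ccccc1 | intermediate
25 | [(2E,6E)-3,7-dimethylnona-2,6,8-trien-1-yl] phenyl sulfone | C=C/C(C)=C/CC/C(C)=C/CS(=O)(=O)c1ccccc1 | intermediate
26 | 9-[(3E,7E)-3,7-dimethyl-9-(phenylsulfonyl)nona-3,7-dien-1-yl]-9-borabicyclo[3.3.1]nonane | C1CCC2CCCC1B2CC/C(C)=C/CC/C(C)=C/CS(=O)(=O)c1ccccc1 | intermediate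
27 | (2E,6E,10E)-3,7,11-trimethyl-13-[(1S)-2,6,6-trimethylcyclohex-2-en-1-yl]trideca-2,6,10-trien-1-yl phenyl sulfone | CC1=CCCC(C)(C)[C@@H]1CC/C(C)=C/CC/C(C)=C/CC/C(C)=C/CS(=O)(=O)c1ccccc1 | intermediate
28 | (±)-propylene oxide, 2-methyloxirane | CC1CO1 | starting material
29 | 27 lithiated at the carbon bearing sulfur (C13') | CC1=CCCC(C)(C)[C@@H]1CC/C(C)=C/CC/C(C)=C/CC/C(C)=C/C([Li])S(=O)(=O)c1ccccc1 | intermediate
30 | (5E,9E,13E)-6,10,14-trimethyl-4-(phenylsulfonyl)-16-[(1S)-2,6,6-trimethylcyclohex-2-en-1-yl]hexadeca-5,9,13-trien-2-ol, all four C2/C4 stereoisomers | CC1=CCCC(C)(C)[C@@H]1CC/C(C)=C/CC/C(C)=C/CC/C(C)=C/C(CC(C)O)S(=O)(=O)c1ccccc1 | intermediate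
31 | [(5E,9E,13E)-2-bromo-6,10,14-trimethyl-16-[(1S)-2,6,6-trimethylcyclohex-2-en-1-yl]hexadeca-5,9,13-trien-4-yl] phenyl sulfone, all four C2/C4 stereoisomers (fragment 2) | CC1=CCCC(C)(C)[C@@H]1CC/C(C)=C/CC/C(C)=C/CC/C(C)=C/C(CC(C)Br)S(=O)(=O)c1ccccc1 | intermediate
32 | 9-[(4R,8E)-10-(1,4-dimethoxy-3-methylnaphthalen-2-yl)-4,8-dimethyldec-8-en-1-yl]-9-borabicyclo[3.3.1]nonane | C1CCC2CCCC1B2CCC[C@@H](C)CCC/C(C)=C/Cc1c(C)c(OC)c2ccccc2c1OC | intermediate
33 | 2-[(2E,7R,11S,14E,18E,22E)-3,7,11,15,19,23-hexamethyl-13-(phenylsulfonyl)-25-[(1S)-2,6,6-trimethylcyclohex-2-en-1-yl]pentacosa-2,14,18,22-tetraen-1-yl]-1,4-dimethoxy-3-methylnaphthalene, both C13' epimers | CC1=CCCC(C)(C)[C@@H]1CC/C(C)=C/CC/C(C)=C/CC/C(C)=C/C(S(=O)(=O)c1ccccc1)C[C@@H](C)CCC[C@@H](C)CCC/C(C)=C/Cc1c(C)c(OC)c2ccccc2c1OC | intermediate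
34 | 2-[(2E,7R,11S,14E,18E,22E)-3,7,11,15,19,23-hexamethyl-25-[(1S)-2,6,6-trimethylcyclohex-2-en-1-yl]pentacosa-2,14,18,22-tetraen-1-yl]-1,4-dimethoxy-3-methylnaphthalene | CC1=CCCC(C)(C)[C@@H]1CC/C(C)=C/CC/C(C)=C/CC/C(C)=C/CC[C@@H](C)CCC[C@@H](C)CCC/C(C)=C/Cc1c(C)c(OC)c2ccccc2c1OC | intermediate
35 | 2-methyl-3-[(2E,7R,11S,14E,18E,22E)-3,7,11,15,19,23-hexamethyl-25-[(1S)-2,6,6-trimethylcyclohex-2-en-1-yl]pentacosa-2,14,18,22-tetraen-1-yl]naphthalene-1,4-dione | CC1=CCCC(C)(C)[C@@H]1CC/C(C)=C/CC/C(C)=C/CC/C(C)=C/CC[C@@H](C)CCC[C@@H](C)CCC/C(C)=C/CC1=C(C)C(=O)c2ccccc2C1=O | target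

**Step count and risks**
Total steps: 23. Longest linear sequence: 12 steps (steps 8–13, then 18–23).

Risk 1, step 21. Two processes may spoil it. Catalyst control at C11' may be eroded for one of the two C13' epimer series, because the C13' centre sits inside the nickel chelate. Alkoxide may also deprotonate the acidic allylic C13'–H, which would then displace bromide in a 1,3-elimination to a cyclopropane. The fallback gives up stereoconvergence for a stereospecific coupling. It sets out from 27 and 11 and returns at 34. The anion 29 of sulfone 27 is alkylated with (S)-propylene oxide (C[C@H]1CO1; n-BuLi, THF/DMPU) to give the (2S)-hydroxy sulfone F1. PdCl2(dppp)/LiBHEt3 removes the sulfone to give the (2S)-alcohol F2, and TsCl/pyridine/DMAP gives the (2S)-tosylate F3. Alkene 11 is hydroborated (9-BBN, through 32) and oxidised (NaOH, H2O2) to the primary alcohol F4, which is converted into the bromide F5 (CBr4, PPh3) and then the Grignard reagent F6 (Mg, THF). Coupling of F6 with F3 under CuI/TMEDA/LiOMe catalysis (SN2 with inversion at C11') should give 34 directly.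

Risk 2, step 9. Acid-promoted ionisation and elimination of the allylic alcohol to a diene at 140 °C may outrun bond formation at the hindered alkene terminus next to C(CH3)2. The fallback is an ester-enolate rearrangement at low temperature; it sets out from 13 and returns at 16. Acetylation (Ac2O, pyridine, DMAP) gives the acetate F7. LiN(i-Pr)2 and Me3SiCl in THF at −78 °C give the silyl ketene acetal F8, which on warming undergoes the Ireland–Claisen shift to the silyl ester F9. Aqueous work-up gives the acid F10, and LiAlH4 reduces F10 to 16.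

Risk 3, step 7. Transfer of the alkenyl group from aluminium to zerovalent nickel may be slow, so that the benzylic chloride is consumed by homocoupling or reduction. The fallback reverses the polarity of the coupling; it sets out from 9 and 2 and returns at 11. Alkenylalane 10 is quenched with I2 to give the (E)-alkenyl iodide F11. Chloride 2 is converted with zinc dust and LiCl in THF into the benzylic zinc chloride F12. Negishi coupling of F12 with F11 under Pd(PPh3)4 catalysis should give 11 with retention of the E geometry.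

**Further compounds**
F1 | step 21 | (2S,5E,9E,13E)-6,10,14-trimethyl-4-(phenylsulfonyl)-16-[(1S)-2,6,6-trimethylcyclohex-2-en-1-yl]hexadeca-5,9,13-trien-2-ol, both C4 epimers | CC1=CCCC(C)(C)[C@@H]1CC/C(C)=C/CC/C(C)=C/CC/C(C)=C/C(C[C@H](C)O)S(=O)(=O)c1ccccc1
F2 | step 21 | (2S,5E,9E,13E)-6,10,14-trimethyl-16-[(1S)-2,6,6-trimethylcyclohex-2-en-1-yl]hexadeca-5,9,13-trien-2-ol | CC1=CCCC(C)(C)[C@@H]1CC/C(C)=C/CC/C(C)=C/CC/C(C)=C/CC[C@H](C)O
F3 | step 21 | (2S,5E,9E,13E)-6,10,14-trimethyl-16-[(1S)-2,6,6-trimethylcyclohex-2-en-1-yl]hexadeca-5,9,13-trien-2-yl 4-methylbenzenesulfonate | CC1=CCCC(C)(C)[C@@H]1CC/C(C)=C/CC/C(C)=C/CC/C(C)=C/CC[C@H](C)OS(=O)(=O)c1ccc(C)cc1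
F4 | step 21 | (4S,8E)-10-(1,4-dimethoxy-3-methylnaphthalen-2-yl)-4,8-dimethyldec-8-en-1-ol | OCCC[C@@H](C)CCC/C(C)=C/Cc1c(C)c(OC)c2ccccc2c1OC
F5 | step 21 | 2-[(2E,7S)-10-bromo-3,7-dimethyldec-2-en-1-yl]-1,4-dimethoxy-3-methylnaphthalene | BrCCC[C@@H](C)CCC/C(C)=C/Cc1c(C)c(OC)c2ccccc2c1OC
F6 | step 21 | [(4S,8E)-10-(1,4-dimethoxy-3-methylnaphthalen-2-yl)-4,8-dimethyldec-8-en-1-yl]magnesium bromide | Br[Mg]CCC[C@@H](C)CCC/C(C)=C/Cc1c(C)c(OC)c2ccccc2c1OC
F7 | step 9 | (1R)-2,4,4-trimethylcyclohex-2-en-1-yl acetate | CC(=O)O[C@@H]1CCC(C)(C)C=C1C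
F8 | step 9 | trimethyl({1-[(1R)-2,4,4-trimethylcyclohex-2-en-1-yl]oxyethenyl}oxy)silane | C=C(O[Si](C)(C)C)O[C@@H]1CCC(C)(C)C=C1C
F9 | step 9 | trimethylsilyl 2-[(1S)-2,6,6-trimethylcyclohex-2-en-1-yl]acetate | CC1=CCCC(C)(C)[C@@H]1CC(=O)O[Si](C)(C)C
F10 | step 9 | 2-[(1S)-2,6,6-trimethylcyclohex-2-en-1-yl]acetic acid | CC1=CCCC(C)(C)[C@@H]1CC(=O)O
F11 | step 7 | (1E,6S)-1-iodo-2,6-dimethylnona-1,8-diene | C=CC[C@@H](C)CCC/C(C)=C/I
F12 | step 7 | [(1,4-dimethoxy-3-methylnaphthalen-2-yl)methyl]zinc chloride | Cl[Zn]Cc1c(C)c(OC)c2ccccc2c1OC
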